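## Retrosynthetic overview
- The target comes from six-fold O-demethylation, preceded by a Heck coupling at C5 of a 5-chloro-2,3-diaryl-2,3-dihydrobenzofuran with 3,5-dimethoxystyrene (ring A = benzo ring, ring C = aryl on C2, ring D = aryl on C3).
- The plan rests on one feature: C2 is the benzylic carbon of catechol ring C and stands para to the ring C 4'-hydroxyl. C2 can therefore travel as CH2 and be unmasked as the exocyclic carbon of a ring C para-quinone methide, which the ring A oxygen O1 attacks, so O1–C2 is the key disconnection.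
- In the open-chain bisphenol, C3 comes from iridium-catalysed asymmetric hydrogenation of one (E)-triarylethylene. That alkene comes from two stereodefined Suzuki couplings on the gem-dibromoalkene of O-silylated vanillin.
- Ring order: all four benzene rings are bought. The dihydrofuran ring is the only ring formed, in the key step, after C3 is set and before the stilbene is attached.

Key step: step 8

Assumption: the (S)-ligand is paired with the (E)-alkene by analogy with the face this catalyst family selects on (E)-1,2-diarylpropenes, ring A taking the place of the aryl group cis to the vinylic hydrogen. Should a trial run show the opposite sense, the (R)-ligand is used on the same alkene.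

## Route

Step 1
Reactants: 1 vanillin (4-hydroxy-3-methoxybenzaldehyde)
Product: 2 3-methoxy-4-(triisopropylsilyloxy)benzaldehyde
Conditions: TIPSCl, imidazole, DMF, rt
Reagents that add atoms: triisopropylsilyl chloride (TIPSCl), CC(C)[Si](Cl)(C(C)C)C(C)C
Why: Imidazole-promoted O-silylation of a phenol, with the bulky TIPS group chosen because it must outlast two aqueous-carbonate Suzuki couplings.

Step 2
Reactants: 2 3-methoxy-4-(triisopropylsilyloxy)benzaldehyde
Product: 3 [4-(2,2-dibromoethenyl)-2-methoxyphenoxy]triisopropylsilane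
Conditions: CBr4, PPh3, CH2Cl2, 0 °C
Reagents that add atoms: carbon tetrabromide, BrC(Br)(Br)Br
Why: Ramirez gem-dibromoolefination (first stage of the Corey–Fuchs sequence), in which the ylide formed in the flask undergoes a Wittig reaction with a non-enolisable aryl aldehyde.

Step 3
Reactants: 3 [4-(2,2-dibromoethenyl)-2-methoxyphenoxy]triisopropylsilane; 4 (5-chloro-2-hydroxyphenyl)boronic acid
Product: 5 2-{(Z)-1-bromo-2-[3-methoxy-4-(triisopropylsilyloxy)phenyl]ethenyl}-4-chlorophenol
Conditions: Pd2(dba)3 (2.5 mol %), P(2-furyl)3 (15 mol %), Na2CO3 (aq), 1,4-dioxane, 65 °C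
Reagents that add atoms: none
Why: Trans-selective Suzuki–Miyaura mono-coupling of a 1,1-dibromoalkene, in which zerovalent palladium inserts first into the less hindered C–Br bond trans to ring C, so ring A enters trans to ring C, while the weakly donating furylphosphine leaves the second C–Br bond and the aryl chloride alone.

Step 4
Reactants: 5 2-{(Z)-1-bromo-2-[3-methoxy-4-(triisopropylsilyloxy)phenyl]ethenyl}-4-chlorophenol
Product: 6 {2-[(Z)-1-bromo-2-(3-methoxy-4-triisopropylsilyloxyphenyl)ethenyl]-4-chlorophenoxy}triisopropylsilane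
Conditions: TIPSOTf, 2,6-lutidine, CH2Cl2, 0 °C to rt
Reagents that add atoms: triisopropylsilyl triflate (TIPSOTf), CC(C)[Si](OS(=O)(=O)C(F)(F)F)(C(C)C)C(C)C
Why: Silyl triflate silylation of a hindered phenol, done at the bromoalkene stage so that no triarylethylene ever carries a free ortho-hydroxyl, which would invite acid-induced E/Z scrambling, premature racemic ring closure and binding to the cationic iridium catalyst.

Step 5
Reactants: 6 {2-[(Z)-1-bromo-2-(3-methoxy-4-triisopropylsilyloxyphenyl)ethenyl]-4-chlorophenoxy}triisopropylsilane; 7 (3,5-dimethoxyphenyl)boronic acid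
Product: 8 (E)-1-(5-chloro-2-triisopropylsilyloxyphenyl)-1-(3,5-dimethoxyphenyl)-2-(3-methoxy-4-triisopropylsilyloxyphenyl)ethene (ring A trans to ring C, ring D cis to ring C)
Conditions: Pd(PPh3)4 (5 mol %), Na2CO3 (2 M aq), toluene/EtOH, 85 °C
Reagents that add atoms: none
Why: Suzuki–Miyaura coupling of an alkenyl bromide with retention of geometry, which should give a single triarylethylene isomer, and Pd(PPh3)4 does not insert into the electron-rich aryl chloride at this temperature.

Step 6
Reactants: 8 (E)-triarylethylene bis-TIPS ether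
Product: 9 (1S)-1-(5-chloro-2-triisopropylsilyloxyphenyl)-1-(3,5-dimethoxyphenyl)-2-(3-methoxy-4-triisopropylsilyloxyphenyl)ethane
Conditions: [Ir(cod)((S)-t-Bu-PHOX)]BArF (2 mol %), H2 (50 bar), CH2Cl2, rt
Reagents that add atoms: none
Why: Asymmetric hydrogenation of an unfunctionalised trisubstituted alkene with a cationic iridium N,P-ligand catalyst, a reaction type that extends to 1,1-diaryl and triaryl alkenes, in which the catalyst pocket recognises where the lone vinylic hydrogen sits, so the geometrically pure (E)-alkene should be reduced from one face and C3 is set as S, while the aryl chloride and silyl ethers are untouched.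

Step 7
Reactants: 9 (1S)-bis-TIPS triarylethane
Product: 10 4-chloro-2-[(1S)-1-(3,5-dimethoxyphenyl)-2-(4-hydroxy-3-methoxyphenyl)ethyl]phenol
Conditions: TBAF (2.4 equiv), AcOH (2.4 equiv), THF, 0 °C to rt
Reagents that add atoms: none
Why: Fluoride cleavage of both aryl silyl ethers, buffered with acetic acid so that no electron-rich phenoxide is left exposed to air.

Step 8
Reactants: 10 4-chloro-2-[(1S)-1-(3,5-dimethoxyphenyl)-2-(4-hydroxy-3-methoxyphenyl)ethyl]phenol
Product: 12 (2S,3S)-5-chloro-3-(3,5-dimethoxyphenyl)-2-(4-hydroxy-3-methoxyphenyl)-2,3-dihydro-1-benzofuran (trans), via para-quinone methide 11 (not isolated)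
Conditions: Ag2O (1.1 equiv, freshly precipitated), 4 Å MS, CH2Cl2 (0.01 M), rt, dark, argon; filtration through Celite as soon as 10 is consumed
Reagents that add atoms: none
Why: Ag2O, which offers two monovalent silver centres and so two electrons' worth of oxidation, takes the ring C guaiacol to its phenoxyl radical and then, with loss of one C2 hydrogen, to para-quinone methide 11, in which C2 is the electrophilic exocyclic carbon. The ring A hydroxyl adds to C2 (oxa-1,6-addition), which forms O1–C2, closes the dihydrofuran ring in the 5-exo-trig mode and lets ring C regain aromaticity. The closest known reaction types are the Ag2O dehydrogenation of 4-alkyl-2-methoxyphenols to para-quinone methides and the phenol-to-quinone-methide closure that completes dihydrobenzofuran neolignans. C2 is controlled by C3: allylic 1,3-strain holds the C3–H bond in the plane of the quinone methide, rings A and D then lie on opposite faces, and O1 can reach C2 only from the ring A face, which leaves ring C cis to the C3 hydrogen and trans to ring D, that is (2S,3S), also the more stable isomer. The step needs oxidation of ring C ahead of ring A, secured by the ortho-methoxy group that weakens the ring C O–H bond while chlorine makes the ring A phenol harder to oxidise, and it needs ring closure ahead of radical dimerisation, secured by high dilution and the proximity of O1. A near-stoichiometric charge of oxidant, a neutral aprotic medium and prompt filtration guard against tautomerisation of 11 through its C3–H (loss of C3) and against further dehydrogenation of 12 to the benzofuran.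

Step 9
Reactants: 12 (2S,3S)-5-chloro-3-(3,5-dimethoxyphenyl)-2-(4-hydroxy-3-methoxyphenyl)-2,3-dihydro-1-benzofuran
Product: 13 (2S,3S)-5-chloro-2-(3,4-dimethoxyphenyl)-3-(3,5-dimethoxyphenyl)-2,3-dihydro-1-benzofuran
Conditions: MeI, K2CO3, acetone, rt
Reagents that add atoms: iodomethane (MeI), CI
Why: Williamson O-methylation, which caps the ring C para-hydroxyl so that its phenoxide cannot expel O1 and reopen the quinone methide in the hot, basic Heck step, and the extra methyl group leaves with the others in the last step.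

Step 10
Reactants: 13 (2S,3S)-5-chloro-2-(3,4-dimethoxyphenyl)-3-(3,5-dimethoxyphenyl)-2,3-dihydro-1-benzofuran; 14 3,5-dimethoxystyrene
Product: 15 (2S,3S)-2-(3,4-dimethoxyphenyl)-3-(3,5-dimethoxyphenyl)-5-[(E)-2-(3,5-dimethoxyphenyl)ethenyl]-2,3-dihydro-1-benzofuran
Conditions: Pd2(dba)3 (2.5 mol %), P(t-Bu)3 (10 mol %), Cy2NMe, 1,4-dioxane, 110 °C
Reagents that add atoms: none
Why: Mizoroki–Heck reaction of an electron-rich aryl chloride, made possible by the bulky electron-rich phosphine, in which syn carbopalladation at the terminal styrene carbon followed by syn beta-hydride elimination gives the (E)-stilbene, and the tertiary amine base leaves C2 and C3 alone.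

Step 11
Reactants: 15 hexamethyl ether of the target
Product: 16 4-{(2S,3S)-3-(3,5-dihydroxyphenyl)-5-[(E)-2-(3,5-dihydroxyphenyl)ethenyl]-2,3-dihydro-1-benzofuran-2-yl}benzene-1,2-diol (CNP0207985.1)
Conditions: BBr3 (12 equiv), CH2Cl2, −78 °C to rt, argon; then ice/H2O
Reagents that add atoms: none
Why: Boron tribromide cleavage of aryl methyl ethers (Lewis acid complexation, then bromide attack on the methyl carbon), which should spare the stilbene and both stereocentres because the only other ether, O1–C2, is a cyclic secondary one whose ionisation, if it occurs, is reversible and returns the trans ring.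

## Compound list
1 | vanillin | COc1cc(C=O)ccc1O | starting material
2 | 3-methoxy-4-(triisopropylsilyloxy)benzaldehyde | COc1cc(C=O)ccc1O[Si](C(C)C)(C(C)C)C(C)C | intermediate
3 | [4-(2,2-dibromoethenyl)-2-methoxyphenoxy]triisopropylsilane | COc1cc(C=C(Br)Br)ccc1O[Si](C(C)C)(C(C)C)C(C)C | intermediate
4 | (5-chloro-2-hydroxyphenyl)boronic acid | OB(O)c1cc(Cl)ccc1O | starting material
5 | 2-{(Z)-1-bromo-2-[3-methoxy-4-(triisopropylsilyloxy)phenyl]ethenyl}-4-chlorophenol | COc1cc(/C=C(\Br)c2cc(Cl)ccc2O)ccc1O[Si](C(C)C)(C(C)C)C(C)C | intermediate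
6 | bis-TIPS (Z)-bromoalkene | COc1cc(/C=C(\Br)c2cc(Cl)ccc2O[Si](C(C)C)(C(C)C)C(C)C)ccc1O[Si](C(C)C)(C(C)C)C(C)C | intermediate
7 | (3,5-dimethoxyphenyl)boronic acid | COc1cc(B(O)O)cc(OC)c1 | starting material
8 | bis-TIPS (E)-triarylethylene | COc1cc(/C=C(\c2cc(OC)cc(OC)c2)c2cc(Cl)ccc2O[Si](C(C)C)(C(C)C)C(C)C)ccc1O[Si](C(C)C)(C(C)C)C(C)C | intermediate
9 | bis-TIPS (1S)-triarylethane | CC(C)[Si](C(C)C)(C(C)C)Oc1ccc(Cl)cc1[C@H](c1cc(OC)cc(OC)c1)Cc1ccc(O[Si](C(C)C)(C(C)C)C(C)C)c(OC)c1 | intermediate
10 | 4-chloro-2-[(1S)-1-(3,5-dimethoxyphenyl)-2-(4-hydroxy-3-methoxyphenyl)ethyl]phenol | Oc1ccc(Cl)cc1[C@H](c1cc(OC)cc(OC)c1)Cc1ccc(O)c(OC)c1 | intermediate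
11 | 4-[(2S)-2-(5-chloro-2-hydroxyphenyl)-2-(3,5-dimethoxyphenyl)ethylidene]-2-methoxycyclohexa-2,5-dien-1-one (exocyclic C=C geometry not defined, both forms converge on 12) | Oc1ccc(Cl)cc1[C@H](c1cc(OC)cc(OC)c1)C=C1C=CC(=O)C(OC)=C1 | intermediate
12 | (2S,3S)-5-chloro-3-(3,5-dimethoxyphenyl)-2-(4-hydroxy-3-methoxyphenyl)-2,3-dihydro-1-benzofuran | Clc1ccc2c(c1)[C@H](c1cc(OC)cc(OC)c1)[C@@H](c1ccc(O)c(OC)c1)O2 | intermediate
13 | (2S,3S)-5-chloro-2-(3,4-dimethoxyphenyl)-3-(3,5-dimethoxyphenyl)-2,3-dihydro-1-benzofuran | Clc1ccc2c(c1)[C@H](c1cc(OC)cc(OC)c1)[C@@H](c1ccc(OC)c(OC)c1)O2 | intermediate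
14 | 3,5-dimethoxystyrene | C=Cc1cc(OC)cc(OC)c1 | starting material
15 | hexamethyl ether of the target | COc1cc(OC)cc(/C=C/c2ccc3c(c2)[C@H](c2cc(OC)cc(OC)c2)[C@@H](c2ccc(OC)c(OC)c2)O3)c1 | intermediate
16 | CNP0207985.1 | Oc1cc(O)cc(/C=C/c2ccc3c(c2)[C@H](c2cc(O)cc(O)c2)[C@@H](c2ccc(O)c(O)c2)O3)c1 | target

Total step count: 11. Longest linear sequence: 11 steps (1 to 16).

## Steps most likely to fail

**Step 8.** Three processes threaten this step.
- Bimolecular coupling of the ring C phenoxyl radical through its free ortho carbon may outrun loss of the C2 hydrogen.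
- The quinone methide may tautomerise through its doubly benzylic C3–H to the hydroxystilbene, which erases C3.
- The product phenol may be dehydrogenated further to the benzofuran.

The fallback replaces the oxidative entry by a redox-neutral ring closure followed by resolution, and it sets out from 8. Desilylation (TBAF/AcOH, THF) should give 4-chloro-2-[(E)-1-(3,5-dimethoxyphenyl)-2-(4-hydroxy-3-methoxyphenyl)ethenyl]phenol F1. Treatment with CF3CO2H in CH2Cl2 at 0 °C protonates C3, and the C2 cation so formed is the O-protonated form of the same quinone methide. The ring A hydroxyl then closes it under thermodynamic control to racemic trans-5-chloro-3-(3,5-dimethoxyphenyl)-2-(4-hydroxy-3-methoxyphenyl)-2,3-dihydro-1-benzofuran F2. Preparative chromatography on a polysaccharide-type chiral stationary phase delivers the (2S,3S)-enantiomer, and the route is rejoined at 12.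

**Step 6.** Turnover may be slow at an alkene flanked by an ortho-silyloxyaryl group. Acidic iridium hydride species may isomerise the electron-rich alkene (E to Z) before reduction, with loss of facial fidelity.

The fallback is a substrate-directed hydrogenation and sets out from 5. Coupling with 7 without prior silylation (Pd(PPh3)4, aq Na2CO3, toluene/EtOH, 85 °C) should give 4-chloro-2-{(E)-1-(3,5-dimethoxyphenyl)-2-[3-methoxy-4-(triisopropylsilyloxy)phenyl]ethenyl}phenol F3, which is used at once. It is hydrogenated with [Rh(cod)2]BF4 and a Josiphos-type ferrocenyl diphosphine (antipode chosen by a trial run), Et3N, MeOH and H2. In this hydroxyl-directed reduction of a 2-(1-arylvinyl)phenol, the phenoxide binds monovalent rhodium and brings it to the alkene. The product should be 4-chloro-2-{(1S)-1-(3,5-dimethoxyphenyl)-2-[3-methoxy-4-(triisopropylsilyloxy)phenyl]ethyl}phenol F4. TBAF/AcOH then rejoins the route at 10.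

**Step 11.** The six-fold demethylation needs a large excess of Lewis acid and long contact. During that time the O1–C2 bond may ionise with help from the ring C para oxygen, and the electron-rich stilbene may undergo acid-induced addition or oligomerisation.

The fallback changes the protecting-group plan so that the last step is a mild solvolysis, and it sets out from 12.
- BBr3 (CH2Cl2, −78 to 0 °C), now acting on only three methyl ethers and with no stilbene present, should give (2S,3S)-5-chloro-2-(3,4-dihydroxyphenyl)-3-(3,5-dihydroxyphenyl)-2,3-dihydro-1-benzofuran F5.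
- Ac2O/pyridine should give its tetraacetate F6.
- Heck coupling under the conditions of step 10 with commercial 3,5-diacetoxystyrene (C=Cc1cc(OC(C)=O)cc(OC(C)=O)c1) should give the hexaacetate of the target F7.
- Transesterification (catalytic K2CO3, degassed MeOH, 0 °C, then AcOH) arrives at 16.

## Further compounds
F1 | step 8 | 4-chloro-2-[(E)-1-(3,5-dimethoxyphenyl)-2-(4-hydroxy-3-methoxyphenyl)ethenyl]phenol | COc1cc(/C=C(\c2cc(OC)cc(OC)c2)c2cc(Cl)ccc2O)ccc1O
F2 | step 8 | racemic trans-5-chloro-3-(3,5-dimethoxyphenyl)-2-(4-hydroxy-3-methoxyphenyl)-2,3-dihydro-1-benzofuran (both enantiomers) | Clc1ccc2c(c1)[C@H](c1cc(OC)cc(OC)c1)[C@@H](c1ccc(O)c(OC)c1)O2.Clc1ccc2c(c1)[C@@H](c1cc(OC)cc(OC)c1)[C@H](c1ccc(O)c(OC)c1)O2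
F3 | step 6 | 4-chloro-2-{(E)-1-(3,5-dimethoxyphenyl)-2-[3-methoxy-4-(triisopropylsilyloxy)phenyl]ethenyl}phenol | COc1cc(/C=C(\c2cc(OC)cc(OC)c2)c2cc(Cl)ccc2O)ccc1O[Si](C(C)C)(C(C)C)C(C)C
F4 | step 6 | 4-chloro-2-{(1S)-1-(3,5-dimethoxyphenyl)-2-[3-methoxy-4-(triisopropylsilyloxy)phenyl]ethyl}phenol | Oc1ccc(Cl)cc1[C@H](c1cc(OC)cc(OC)c1)Cc1ccc(O[Si](C(C)C)(C(C)C)C(C)C)c(OC)c1
F5 | step 11 | (2S,3S)-5-chloro-2-(3,4-dihydroxyphenyl)-3-(3,5-dihydroxyphenyl)-2,3-dihydro-1-benzofuran | Clc1ccc2c(c1)[C@H](c1cc(O)cc(O)c1)[C@@H](c1ccc(O)c(O)c1)O2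
F6 | step 11 | tetraacetate of F5 | Clc1ccc2c(c1)[C@H](c1cc(OC(C)=O)cc(OC(C)=O)c1)[C@@H](c1ccc(OC(C)=O)c(OC(C)=O)c1)O2
F7 | step 11 | hexaacetate of 16 | CC(=O)Oc1cc(OC(C)=O)cc(/C=C/c2ccc3c(c2)[C@H](c2cc(OC(C)=O)cc(OC(C)=O)c2)[C@@H](c2ccc(OC(C)=O)c(OC(C)=O)c2)O3)c1
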